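If you take over this flask, go by its readings before any model of them.

in all of them: free monomer 0.010 M; initiator 2.5 mol%

|  | protic impurity | remark | time |
|---|---|---|---|
| north | 1 mM | the very flask that is asked about, followed so far |  |
| flask | 1.00 mM |  | 2.5 h |

north run (percent of the free monomer charged)

| time / min | monomer in chains / % | side product / % | free monomer / % |
|---|---|---|---|
| 2.00 | 17.0 | 46.8 | 27.2 |
| 6.00 | 16.1 | 71.8 | 1.4 |
| 10.0 | 17.0 | 73.9 | 1.3 |
| 15.0 | 17.0 | 75.5 | 0.3 |
| 25.0 | 15.6 | 74.6 | 0.7 |
| 30.0 | 18.9 | 73.4 | 0.8 |

(standard deviation of a reading: 1 percentage point)

- a species is counted by the free monomer in it: one side product counts as two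
- the reaction counts as stopped when no species that holds the free monomer changes by six tenths of a point or more over the second half of the time

- which holds at 2.5 h: what has brought the reaction to rest, or that it has not come to rest (all of the free monomer has reacted / it is still moving / no working catalyst is left)
- amount of monomer in chains at 2.5 h, in percent of the free monomer charged
- amount of side product at 2.5 h, in percent of the free monomer charged

Free monomer read 27.2% at 2.00 min and 0.8% at 30.0 min. Now follow one free monomer to its fork: as I read it, it enters a chain, meets a chain and goes with it into side product, or goes to the protic impurity. Between the first two readings side product rose 25 percentage points while chains moved 0.9 points, so take chains as made and eaten at one pace, a quasi-steady state. Carry the chains held per initiator, the holding ratio, as my own reckoning, read off scattered readings: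

level of chains = mean of the six readings = 16.9%

holding ratio = level / initiator loading = 6.77

Expect chains at that level when you come. Add no initiator, and wait for nothing.

The forecast says all of the free monomer has reacted, with chains 17% (16% to 18%) and side product 74.6% (73.5% to 75.8%): “the reaction stopped because the monomer ran out”.

The flask gives all of the free monomer has reacted, chains 16.4%, side product 73.6%.

    free monomer + initiator → living end + monomer in chains (k = 21.0 M⁻¹ s⁻¹)
    free monomer + living end → monomer in chains + living end, rate k2*[living end]*[free monomer] (k = 24.0 M⁻¹ s⁻¹)
    free monomer + monomer in chains → side product (k = 3.50 M⁻¹ s⁻¹)
    protic impurity + free monomer → quenched substrate (k = 41.0 M⁻¹ s⁻¹)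

Chains per initiator in the asked flask come to 6.55, with free monomer at 0%. Put the carried ratio on the neighbouring flask, the same charge with 10 mol% of initiator: it gives 67.7% in chains. That flask holds 42.4% in chains, less than the ratio gives, and 47.6% in side product. Its free monomer stands at 0% with chains 25 points under that figure.

Readings and results were generated by integration from invented constants, noise included.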